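**Assumption:** The target has no stereocentre and no hindered axis, so it is achiral and "single enantiomer" needs no stereocontrol. The stereocentres that appear in a few intermediates are racemic and disappear on aromatisation.

## Retrosynthetic overview
1. Endgame: hydrogenolysis of a 2'-O-benzyl ether, preceded by methylation of the free 8-OH of a 5,8-dihydroxy-6,7-dimethoxyflavone (the 5-OH is shielded by chelation).
2. Key disconnection: all of ring A is removed by a Moore–Liebeskind benzannulation of a 4-hydroxy-4-(4-pyranonyl)cyclobutenone. Dimethyl squarate supplies C5–C8 and all four of their oxygens in one piece.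
3. The cyclobutenone comes from C–H magnesiation of a 2-aryl-3-methoxy-4-pyranone and 1,2-addition to dimethyl squarate.
4. The arylpyranone comes from a Negishi coupling of 2-bromo-3-methoxy-4-pyranone (from pyromeconic acid) and the arylzinc made from O-benzyl-2-bromo-5-methoxyphenol.
5. Ring order: B (bought), then C (bought as the pyranone), then A (formed last). This reverses the usual acetophenone/chalcone logic.

## Route

Step 1
Reactants: 1 3-hydroxy-4H-pyran-4-one (pyromeconic acid)
Product: 2 2-bromo-3-hydroxy-4H-pyran-4-one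
Conditions: NBS (1.0 equiv), MeCN, 0 °C to rt, dark
Reagents that add atoms: N-bromosuccinimide, O=C1CCC(=O)N1Br
Why: Electrophilic bromination of an enol, in which the free 3-OH makes C2 (the enol β-carbon) by far the most nucleophilic ring position, as in the 6-halogenation of kojic acid.

Step 2
Reactants: 2 2-bromo-3-hydroxy-4H-pyran-4-one
Product: 3 2-bromo-3-methoxy-4H-pyran-4-one
Conditions: MeI (2 equiv), K2CO3 (1.2 equiv), acetone, rt
Reagents that add atoms: iodomethane, CI
Why: Williamson O-alkylation, in which the acidic enol (pKa about 8) is deprotonated by K2CO3 and methylated on oxygen faster than any oxygen nucleophile can displace the C2 bromide.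

Step 3
Reactants: 4 2-bromo-5-methoxyphenol
Product: 5 2-(benzyloxy)-1-bromo-4-methoxybenzene
Conditions: BnBr (1.1 equiv), K2CO3 (1.5 equiv), DMF, rt
Reagents that add atoms: benzyl bromide, BrCc1ccccc1
Why: Williamson ether synthesis, chosen because the benzyl group survives n-BuLi at −78 °C, the TMP base, 110 °C and K2CO3 and leaves at the end under neutral hydrogenolysis.

Step 4
Reactants: 5 2-(benzyloxy)-1-bromo-4-methoxybenzene; 3 2-bromo-3-methoxy-4H-pyran-4-one
Product: 8 2-[2-(benzyloxy)-4-methoxyphenyl]-3-methoxy-4H-pyran-4-one, via aryllithium 6 (not isolated), via arylzinc chloride 7 (not isolated)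
Conditions: 5, n-BuLi (1.05 equiv), THF, −78 °C; ZnCl2 (1.1 equiv), −78 °C to rt; then 3 (0.9 equiv), Pd(PPh3)4 (5 mol %), THF, rt to 50 °C
Reagents that add atoms: none
Why: Bromine–lithium exchange and transmetalation give a non-basic arylzinc for a Negishi coupling, in which zerovalent palladium inserts readily into the C2–Br bond (a vinylogous acyl bromide) and the base-free medium spares the nucleophile-sensitive pyranone.

Step 5
Reactants: 8 2-[2-(benzyloxy)-4-methoxyphenyl]-3-methoxy-4H-pyran-4-one; 9 dimethyl squarate (3,4-dimethoxycyclobut-3-ene-1,2-dione)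
Product: 12 4-{6-[2-(benzyloxy)-4-methoxyphenyl]-5-methoxy-4-oxo-4H-pyran-3-yl}-4-hydroxy-2,3-dimethoxycyclobut-2-en-1-one (racemic), via magnesiated pyranone 10 (not isolated), via magnesium alkoxide 11 (not isolated)
Conditions: TMPMgCl·LiCl (1.2 equiv), THF, −40 °C, 45 min; cannulated into 9 (1.5 equiv), THF, −78 °C; sat. aq NH4Cl, −78 to 0 °C
Reagents that add atoms: none
Why: Proposed new method: the non-nucleophilic TMP-magnesium base binds the C4 carbonyl and removes the neighbouring C5–H (complex-induced proximity effect; closest known reaction type is the directed TMP-metal deprotonation of chromones at C3 and uracils at C5, and related β-oxygenated alkenylmagnesiums hold at about −30 °C without β-elimination), the alkenylmagnesium then adds 1,2 to one of the two equivalent strained carbonyls of 9 as organolithium and Grignard reagents do, the new carbinol centre is racemic and is erased in step 6, and because 9 is symmetric and both its carbonyl carbons end as C–OH, any C6-metalated regioisomer converges on the same hydroquinone in step 6.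

Step 6
Reactants: 12 4-{6-[2-(benzyloxy)-4-methoxyphenyl]-5-methoxy-4-oxo-4H-pyran-3-yl}-4-hydroxy-2,3-dimethoxycyclobut-2-en-1-one
Product: 16 2-[2-(benzyloxy)-4-methoxyphenyl]-5-hydroxy-3,6,7,8-tetramethoxy-4H-chromen-4-one, via dienylketene 13 (not isolated), via 8aH-dienone 14 (not isolated), via hydroquinone 15 (not isolated)
Conditions: degassed PhMe, 110 °C, Ar, 2 h; cool, then acetone, K2CO3 (1.5 equiv), Me2SO4 (1.05 equiv), 50 °C, Ar
Reagents that add atoms: dimethyl sulfate, COS(=O)(=O)OC
Why: Moore–Liebeskind benzannulation, in which conrotatory 4π opening with the OH turning outward (torquoselectivity) places the pyranone C5=C6 bond beside the ketene, 6π electrocyclisation and tautomerisation build ring A as the 5,8-dihydroxy-6,7-dimethoxy pattern with loss of the transient stereocentres, and a Williamson methylation with one equivalent of Me2SO4 then takes only the free 8-OH because the 5-OH is locked in a hydrogen bond to the C4 carbonyl.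

Step 7
Reactants: 16 2-[2-(benzyloxy)-4-methoxyphenyl]-5-hydroxy-3,6,7,8-tetramethoxy-4H-chromen-4-one
Product: 17 5-hydroxy-2-(2-hydroxy-4-methoxyphenyl)-3,6,7,8-tetramethoxy-4H-chromen-4-one (5,2'-dihydroxy-3,6,7,8,4'-pentamethoxyflavone)
Conditions: H2 (1 atm), Pd/C (10 wt %), EtOAc–MeOH, rt
Reagents that add atoms: none
Why: Catalytic hydrogenolysis of the aryl benzyl ether, under which the tetrasubstituted C2=C3 bond, the methyl ethers and the chelated phenol are inert at 1 atm.

## Compound list
1 | 3-hydroxy-4H-pyran-4-one (pyromeconic acid) | O=c1ccocc1O | starting material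
2 | 2-bromo-3-hydroxy-4H-pyran-4-one | O=c1ccoc(Br)c1O | intermediate
3 | 2-bromo-3-methoxy-4H-pyran-4-one | COc1c(Br)occc1=O | intermediate
4 | 2-bromo-5-methoxyphenol | COc1ccc(Br)c(O)c1 | starting material
5 | 2-(benzyloxy)-1-bromo-4-methoxybenzene | COc1ccc(Br)c(OCc2ccccc2)c1 | intermediate
6 | [2-(benzyloxy)-4-methoxyphenyl]lithium | [Li]c1ccc(OC)cc1OCc1ccccc1 | intermediate
7 | [2-(benzyloxy)-4-methoxyphenyl]zinc chloride | Cl[Zn]c1ccc(OC)cc1OCc1ccccc1 | intermediate
8 | 2-[2-(benzyloxy)-4-methoxyphenyl]-3-methoxy-4H-pyran-4-one | COc1ccc(-c2occc(=O)c2OC)c(OCc2ccccc2)c1 | intermediate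
9 | dimethyl squarate (3,4-dimethoxycyclobut-3-ene-1,2-dione) | COC1=C(OC)C(=O)C1=O | starting material
10 | {6-[2-(benzyloxy)-4-methoxyphenyl]-5-methoxy-4-oxo-4H-pyran-3-yl}magnesium chloride (C5 of 8 metalated) | COc1ccc(-c2occ([Mg]Cl)c(=O)c2OC)c(OCc2ccccc2)c1 | intermediate
11 | chloromagnesium alkoxide of 12 (racemic) | COC1=C(OC)C(O[Mg]Cl)(c2coc(-c3ccc(OC)cc3OCc3ccccc3)c(OC)c2=O)C1=O | intermediate
12 | 4-{6-[2-(benzyloxy)-4-methoxyphenyl]-5-methoxy-4-oxo-4H-pyran-3-yl}-4-hydroxy-2,3-dimethoxycyclobut-2-en-1-one (racemic) | COC1=C(OC)C(O)(c2coc(-c3ccc(OC)cc3OCc3ccccc3)c(OC)c2=O)C1=O | intermediate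
13 | (Z)-4-{6-[2-(benzyloxy)-4-methoxyphenyl]-5-methoxy-4-oxo-4H-pyran-3-yl}-4-hydroxy-2,3-dimethoxybuta-1,3-dien-1-one (dienylketene, OH outward) | O=C=C(OC)/C(OC)=C(/O)c1coc(-c2ccc(OC)cc2OCc2ccccc2)c(OC)c1=O | intermediate
14 | 2-[2-(benzyloxy)-4-methoxyphenyl]-5-hydroxy-3,6,7-trimethoxy-8aH-chromene-4,8-dione (racemic at C8a) | COC1=C(OC)C(O)=C2C(=O)C(OC)=C(c3ccc(OC)cc3OCc3ccccc3)OC2C1=O | intermediate
15 | 2-[2-(benzyloxy)-4-methoxyphenyl]-5,8-dihydroxy-3,6,7-trimethoxy-4H-chromen-4-one | COc1ccc(-c2oc3c(O)c(OC)c(OC)c(O)c3c(=O)c2OC)c(OCc2ccccc2)c1 | intermediate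
16 | 2-[2-(benzyloxy)-4-methoxyphenyl]-5-hydroxy-3,6,7,8-tetramethoxy-4H-chromen-4-one | COc1ccc(-c2oc3c(OC)c(OC)c(OC)c(O)c3c(=O)c2OC)c(OCc2ccccc2)c1 | intermediate
17 | 5,2'-dihydroxy-3,6,7,8,4'-pentamethoxyflavone (achiral) | COc1ccc(-c2oc3c(OC)c(OC)c(OC)c(O)c3c(=O)c2OC)c(O)c1 | target

## Step count and risk
Total steps: 7. Longest linear sequence: 6 (steps 1, 2, 4, 5, 6, 7).

**Step 5 (highest risk).** The magnesiated pyranone may form slowly or open by β-elimination of the ring oxygen.
- The fallback sets out from 8 and comes back at 10.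
- It replaces direct deprotonation to a polar C–Mg species by a covalent C–Zn bond and an isolable halide.
- 8 is zincated next to the carbonyl by TMPZnCl·LiCl (THF, rt) to give [6-(2-benzyloxy-4-methoxyphenyl)-5-methoxy-4-oxo-4H-pyran-3-yl]zinc chloride F1.
- I2 converts this into 2-[2-(benzyloxy)-4-methoxyphenyl]-5-iodo-3-methoxy-4H-pyran-4-one F2. Ring B stays untouched because the iodine is consumed by the C–Zn bond.
- Iodine–magnesium exchange with iPrMgCl·LiCl at −78 °C, well below the temperature needed for deprotonation, delivers 10 just before 9 is added.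

**Step 6.** The electrocyclisation has close analogy in alkenyl and heteroaryl cases. The weak point is hydroquinone 15, which can oxidise in air to the 5,8-quinone or be over-methylated.
- The fallback sets out from 15, made in the flask as in step 6, and comes back at 17.
- It replaces selective alkylation by exhaustive alkylation followed by selective dealkylation.
- Excess Me2SO4 and K2CO3 in refluxing acetone give the robust 2-[2-(benzyloxy)-4-methoxyphenyl]-3,5,6,7,8-pentamethoxy-4H-chromen-4-one F3.
- BCl3 with pentamethylbenzene (CH2Cl2, −78 to 0 °C) then cleaves the 5-OMe through the six-membered boron chelate with the C4 carbonyl. It cleaves the benzyl ether in the same operation and gives 17 directly, with no change in step count.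

**Step 4.** The 2-bromopyranone may be degraded, or may couple poorly with the ortho-substituted arylzinc.
- The fallback sets out from 1 and 5 and comes back at 8.
- It reverses the polarity of the coupling, so no halopyranone is needed.
- 1 is O-methylated (MeI, K2CO3, acetone) to 3-methoxy-4H-pyran-4-one F4.
- TMP2Zn·2MgCl2·2LiCl zincates F4 to bis(3-methoxy-4-oxo-4H-pyran-2-yl)zinc F5. MgCl2 on the carbonyl steers the base to the position next to the ring oxygen, and the neighbouring OMe favours C2 over C6.
- A Negishi coupling of F5 with aryl bromide 5, using Pd(OAc)2 and 2-dicyclohexylphosphino-2',6'-dimethoxybiphenyl (THF, 50 °C), gives 8.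

## Further compounds
F1 | step 5 | [6-(2-benzyloxy-4-methoxyphenyl)-5-methoxy-4-oxo-4H-pyran-3-yl]zinc chloride | COc1ccc(-c2occ([Zn]Cl)c(=O)c2OC)c(OCc2ccccc2)c1
F2 | step 5 | 2-[2-(benzyloxy)-4-methoxyphenyl]-5-iodo-3-methoxy-4H-pyran-4-one | COc1ccc(-c2occ(I)c(=O)c2OC)c(OCc2ccccc2)c1
F3 | step 6 | 2-[2-(benzyloxy)-4-methoxyphenyl]-3,5,6,7,8-pentamethoxy-4H-chromen-4-one | COc1ccc(-c2oc3c(OC)c(OC)c(OC)c(OC)c3c(=O)c2OC)c(OCc2ccccc2)c1
F4 | step 4 | 3-methoxy-4H-pyran-4-one | COc1coccc1=O
F5 | step 4 | bis(3-methoxy-4-oxo-4H-pyran-2-yl)zinc | COc1c([Zn]c2occc(=O)c2OC)occc1=O
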